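Ring A is disconnected at C3–C4, between the bromine-bearing carbon and the gem-dimethyl carbon. The key step exploits the fact that C4 is a fully substituted carbon next to ring-fusion carbon C5: an iron hydride turns an isopropenyl group on C5 of a preformed ring B into the tertiary C4 radical, which adds 6-exo to an aldehyde carbon (C3) on the C10 side chain, so the quaternary centre and the trans-fused ring A arise in one operation. The precursor is a cyclohexanone made from (−)-verbenone, whose rigid pinane face sets C10 and C9 before the cyclobutane is opened to unveil the isopropenyl group. Bromine follows through a C2–C3 alkenyl bromide.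

Key step: step 5

Assumption: atom numbers are the labdane numbers of the target; (−)-verbenone is taken as enantiomerically pure, and the (R)-configured LaLi3 binaphthoxide catalyst is assumed to give the 13R epoxide (the mirror-image catalyst would be used if the sense is opposite).

Step 1
Reactants: 1 (−)-verbenone; 2 vinylmagnesium bromide
Product: 3 (1S,4R,5R)-4,6,6-trimethyl-4-vinylbicyclo[3.1.1]heptan-2-one (vinyl on the face opposite the CMe2 bridge)
Conditions: CuBr·SMe2 (10 mol %), THF, −40 → 0 °C; aq. NH4Cl
Reagents that add atoms: none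
Why: Copper-catalysed conjugate (1,4-) addition of a Grignard reagent to the β,β-disubstituted enone should deliver the vinyl group to the face opposite the CMe2 bridge, which sets the quaternary carbon (future C10) with its methyl syn to the bridge.

Step 2
Reactants: 3 vinyl ketone; 4 acrylonitrile
Product: 5 3-[4,6,6-trimethyl-2-oxo-4-vinylbicyclo[3.1.1]heptan-3-yl]propanenitrile (cyanoethyl anti to the CMe2 bridge, cis to vinyl)
Conditions: t-BuOK (10 mol %), t-BuOH/THF, 0 °C → rt
Reagents that add atoms: none
Why: Base-catalysed Michael addition (cyanoethylation) can occur only at the CH2 next to the quaternary carbon because the other α-carbon is a bridgehead, and the acceptor should add from the face opposite the CMe2 bridge, which sets future C9 as the epimer that is also favoured thermodynamically in the bicycle.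

Step 3
Reactants: 5 bicyclic keto nitrile
Product: 7 3-[2-methyl-6-oxo-3-(prop-1-en-2-yl)-2-vinylcyclohexyl]propanenitrile (isopropenyl cis to the C10 methyl; C9 and C10 chains cis to each other), via enol acetate 6 (not isolated)
Conditions: BF3·OEt2 (0.3 equiv), Zn(OAc)2 (0.3 equiv), Ac2O, 0 °C → rt; then K2CO3 (0.2 equiv), MeOH, 0 °C
Reagents that add atoms: none
Why: Lewis-acid-promoted Grob-type (retro-aldol-like) cyclobutane fragmentation of a nopinone-type ketone should break the bridgehead–CMe2 bond α to the carbonyl, trap the enol as its acetate and let the tertiary cation lose a methyl proton to give the isopropenyl group, after which brief methanolysis at 0 °C releases the ketone without touching C5, C9 or C10.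

Step 4
Reactants: 7 ring B ketone
Product: 8 3-[2-methyl-6-oxo-2-(3-oxopropyl)-3-(prop-1-en-2-yl)cyclohexyl]propanenitrile
Conditions: Rh(acac)(CO)2 (1 mol %), PPh3 (10 mol %), CO/H2 (1:1, 10 bar), toluene, 60 °C
Reagents that add atoms: carbon monoxide, [C-]#[O+]
Why: Rhodium-catalysed hydroformylation of the monosubstituted vinyl group on a quaternary carbon should give only the linear aldehyde (C3), while the 1,1-disubstituted isopropenyl group reacts far more slowly and no stereocentre is touched.

Step 5
Reactants: 8 keto aldehyde
Product: 9 3-(6-hydroxy-5,5,8a-trimethyl-2-oxodecahydronaphthalen-1-yl)propanenitrile (trans-decalin; mixture of C3 epimers)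
Conditions: Fe(acac)3 (30 mol %), PhSiH3 (2.5 equiv), EtOH, 60 °C
Reagents that add atoms: none
Why: An iron hydride formed from Fe(acac)3 and PhSiH3 transfers a hydrogen atom to the CH2 terminus of the isopropenyl group (Markovnikov), and the resulting tertiary C4 radical adds to the aldehyde carbon C3, forming the C3–C4 bond, after which the alkoxy radical is reduced to the iron alkoxide and protonated by ethanol. The closest known reaction type is the iron-catalysed hydrogen-atom-transfer reductive radical cyclization of alkene-tethered carbonyl compounds. Ring A closes in the 6-exo-trig mode onto the C=O bond. C5 and C10 are already set and their trans-diequatorial arms can only give the trans-fused decalin, whereas the new carbinol carbon C3 forms without control and is erased in step 7. The step needs hydrogen-atom transfer to the isopropenyl group alone and attack on the aldehyde instead of the ring ketone: the isopropenyl group is the only alkene present, and the ring ketone could be reached only through a strained bridged transition state, while the aldehyde sits on the neighbouring carbon at the right distance.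

Step 6
Reactants: 9 hydroxy ketone
Product: 10 3-(2,6-dihydroxy-2,5,5,8a-tetramethyldecahydronaphthalen-1-yl)propanenitrile (C8 hydroxyl axial, syn to the C10 methyl)
Conditions: MeLi, CeCl3 (MeCeCl2, 3 equiv), THF, −78 °C
Reagents that add atoms: methyllithium, [Li]C
Why: 1,2-Addition of a non-basic organocerium reagent to the ketone of the locked trans-decalin should occur equatorially because the axial C10 methyl blocks the axial path, so the C8 hydroxyl ends axial, syn to the C10 methyl and trans to the C9 chain, while the nitrile is inert at −78 °C.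

Step 7
Reactants: 10 diol
Product: 11 3-(2-hydroxy-2,5,5,8a-tetramethyl-6-oxodecahydronaphthalen-1-yl)propanenitrile
Conditions: (n-Pr4N)RuO4 (5 mol %), NMO, 4 Å MS, CH2Cl2, rt
Reagents that add atoms: none
Why: Ley–Griffith oxidation should convert the secondary C3 alcohol of both epimers into one ketone while the tertiary C8 alcohol and the nitrile stay untouched.

Step 8
Reactants: 11 hydroxy ketone
Product: 12 5-(2-cyanoethyl)-6-hydroxy-1,1,4a,6-tetramethyl-1,4,4a,5,6,7,8,8a-octahydronaphthalen-2-yl trifluoromethanesulfonate
Conditions: KHMDS (2.2 equiv), PhNTf2 (1.2 equiv), THF, −78 °C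
Reagents that add atoms: N-phenylbis(trifluoromethanesulfonimide), O=S(=O)(N(c1ccccc1)S(=O)(=O)C(F)(F)F)C(F)(F)F
Why: Enol triflate formation by O-sulfonylation of the potassium enolate is regiodefined because the C3 ketone can enolise only toward C2 (C4 is quaternary), the second equivalent of base merely holding the hindered C8 hydroxyl as its alkoxide.

Step 9
Reactants: 12 enol triflate
Product: 13 3-(6-bromo-2-hydroxy-2,5,5,8a-tetramethyl-1,2,3,4,4a,5,8,8a-octahydronaphthalen-1-yl)propanenitrile
Conditions: Ni(OAc)2·4H2O (10 mol %), 1,5-cyclooctadiene (25 mol %), Zn (20 mol %), LiBr, DMA/THF, rt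
Reagents that add atoms: lithium bromide, [Li+].[Br-]
Why: Nickel-catalysed halogen exchange of an enol triflate (insertion of zerovalent nickel into the C–O bond, exchange of triflate for bromide on the metal, C–Br reductive elimination) should give the alkenyl bromide with the double bond fixed at C2–C3.

Step 10
Reactants: 13 alkenyl bromide
Product: 14 3-[(1R,2R,4aS,6R,8aR)-6-bromo-2-hydroxy-2,5,5,8a-tetramethyldecahydronaphthalen-1-yl]propanenitrile
Conditions: Mn(dpm)3 (10 mol %), PhSiH3, t-BuOOH, i-PrOH, rt
Reagents that add atoms: none
Why: Mukaiyama-type manganese-hydride hydrogen-atom-transfer hydrogenation of a haloalkene should add H to C2 and then deliver the second hydrogen to the α-bromo radical at C3 from the axial direction, opposite the axial C4 methyl, so that bromine ends equatorial (3R, also the more stable epimer) with the C–Br bond retained.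

Step 11
Reactants: 14 bromo nitrile
Product: 16 4-[(1R,2R,4aS,6R,8aR)-6-bromo-2-hydroxy-2,5,5,8a-tetramethyldecahydronaphthalen-1-yl]butan-2-one, via ketimine 15 (not isolated)
Conditions: MeLi (3 equiv), Et2O, −78 → 0 °C; then aq. NH4Cl, rt
Reagents that add atoms: methyllithium, [Li]C; water, O
Why: Addition of an organolithium to a nitrile stops at the N-lithio ketimine, which is hydrolysed on work-up to the methyl ketone, while the neopentyl equatorial secondary bromide should resist substitution and elimination and the C8 alkoxide returns as the alcohol.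

Step 12
Reactants: 16 methyl ketone
Product: 17 (1R,2R,4aS,6R,8aR)-6-bromo-2,5,5,8a-tetramethyl-1-{2-[(2R)-2-methyloxiran-2-yl]ethyl}decahydronaphthalen-2-ol
Conditions: Me3S(O)I, NaH, LaLi3[(R)-binaphthoxide]3 (5 mol %), (2,4,6-(MeO)3C6H2)3P=O (5 mol %), 5 Å MS, THF, rt
Reagents that add atoms: trimethylsulfoxonium iodide, C[S+](C)(C)=O.[I-]
Why: Catalytic asymmetric Corey–Chaykovsky epoxidation of a methyl ketone with dimethylsulfoxonium methylide should set C13 as R by catalyst control, independent of the remote ring stereocentres.

Step 13
Reactants: 17 epoxide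
Product: 18 (3R,5S,8R,9R,10R,13R)-3-bromolabd-14-ene-8,13-diol (target)
Conditions: Me3SI, n-BuLi (ylide in excess), THF, −10 °C → rt
Reagents that add atoms: trimethylsulfonium iodide, C[S+](C)C.[I-]
Why: One-carbon homologation of an epoxide to an allylic alcohol with dimethylsulfonium methylide (ring opening at CH2, then ylide formation on sulfur and intramolecular β-elimination) should give the vinyl group without breaking the C13–O bond, so C13 stays R.

Compound list
1 | (−)-verbenone, (1S,5S)-4,6,6-trimethylbicyclo[3.1.1]hept-3-en-2-one | O=C1C=C(C)[C@@H]2C[C@H]1C2(C)C | starting material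
2 | vinylmagnesium bromide | C=C[Mg]Br | starting material
3 | (1S,4R,5R)-4,6,6-trimethyl-4-vinylbicyclo[3.1.1]heptan-2-one | O=C1C[C@](C)(C=C)[C@@H]2C[C@H]1C2(C)C | intermediate
4 | acrylonitrile | C=CC#N | starting material
5 | 3-[4,6,6-trimethyl-2-oxo-4-vinylbicyclo[3.1.1]heptan-3-yl]propanenitrile, cyanoethyl anti to the CMe2 bridge | N#CCC[C@@H]1[C@](C)(C=C)[C@@H]2C[C@H](C1=O)C2(C)C | intermediate
6 | 6-(2-cyanoethyl)-5-methyl-4-(prop-1-en-2-yl)-5-vinylcyclohex-1-en-1-yl acetate | N#CCC[C@@H]1[C@](C)(C=C)[C@@H](C(C)=C)CC=C1OC(C)=O | intermediate (not isolated)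
7 | 3-[2-methyl-6-oxo-3-(prop-1-en-2-yl)-2-vinylcyclohexyl]propanenitrile | N#CCC[C@@H]1[C@](C)(C=C)[C@@H](C(C)=C)CCC1=O | intermediate
8 | 3-[2-methyl-6-oxo-2-(3-oxopropyl)-3-(prop-1-en-2-yl)cyclohexyl]propanenitrile | N#CCC[C@@H]1[C@](C)(CCC=O)[C@@H](C(C)=C)CCC1=O | intermediate
9 | 3-(6-hydroxy-5,5,8a-trimethyl-2-oxodecahydronaphthalen-1-yl)propanenitrile, trans-decalin, C3 epimers | N#CCC[C@@H]1[C@]2(C)CCC(O)C(C)(C)[C@H]2CCC1=O | intermediate
10 | 3-(2,6-dihydroxy-2,5,5,8a-tetramethyldecahydronaphthalen-1-yl)propanenitrile, C3 epimers | N#CCC[C@@H]1[C@]2(C)CCC(O)C(C)(C)[C@H]2CC[C@@]1(C)O | intermediate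
11 | 3-(2-hydroxy-2,5,5,8a-tetramethyl-6-oxodecahydronaphthalen-1-yl)propanenitrile | N#CCC[C@@H]1[C@]2(C)CCC(=O)C(C)(C)[C@H]2CC[C@@]1(C)O | intermediate
12 | C2–C3 enol triflate of 11 | N#CCC[C@@H]1[C@]2(C)CC=C(OS(=O)(=O)C(F)(F)F)C(C)(C)[C@H]2CC[C@@]1(C)O | intermediate
13 | C2–C3 alkenyl bromide | N#CCC[C@@H]1[C@]2(C)CC=C(Br)C(C)(C)[C@H]2CC[C@@]1(C)O | intermediate
14 | 3-[(1R,2R,4aS,6R,8aR)-6-bromo-2-hydroxy-2,5,5,8a-tetramethyldecahydronaphthalen-1-yl]propanenitrile | N#CCC[C@@H]1[C@]2(C)CC[C@@H](Br)C(C)(C)[C@H]2CC[C@@]1(C)O | intermediate
15 | ketimine of 16 (N–H form) | CC(=N)CC[C@@H]1[C@]2(C)CC[C@@H](Br)C(C)(C)[C@H]2CC[C@@]1(C)O | intermediate (not isolated)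
16 | 4-[(1R,2R,4aS,6R,8aR)-6-bromo-2-hydroxy-2,5,5,8a-tetramethyldecahydronaphthalen-1-yl]butan-2-one | CC(=O)CC[C@@H]1[C@]2(C)CC[C@@H](Br)C(C)(C)[C@H]2CC[C@@]1(C)O | intermediate
17 | (13R)-13,14-epoxide: 6-bromo-2,5,5,8a-tetramethyl-1-{2-[(2R)-2-methyloxiran-2-yl]ethyl}decahydronaphthalen-2-ol | C[C@]3(CO3)CC[C@@H]1[C@]2(C)CC[C@@H](Br)C(C)(C)[C@H]2CC[C@@]1(C)O | intermediate
18 | (3R,5S,8R,9R,10R,13R)-3-bromolabd-14-ene-8,13-diol | C=C[C@](C)(O)CC[C@@H]1[C@]2(C)CC[C@@H](Br)C(C)(C)[C@H]2CC[C@@]1(C)O | target

Total step count: 13. Longest linear sequence: 13 steps, from compound 1.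

Steps most likely to fail

Step 5: the tertiary radical or the aldehyde may be reduced before cyclization, or the radical addition may revert by β-scission before the alkoxy radical is reduced. The fallback generates the radical from a halide under a tin hydride chain. Compound 8 is treated with HBr (CH2Cl2, −78 °C, Markovnikov hydrobromination of the isopropenyl group) to give the tertiary bromide F1. F1 is then cyclised with Bu3SnH and AIBN (benzene, 80 °C, slow addition), where the stannane traps the alkoxy radical formed after 6-exo addition to the aldehyde. This returns to the route at compound 9.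

Step 6: the hindered C8 ketone may enolise (with loss of the C9 configuration) or be attacked with poor facial selectivity. The fallback builds the methyl carbinol in two stages under thermodynamic control. Compound 9 reacts with dimethylsulfoxonium methylide (Me3S(O)I, NaH, DMSO, rt), where reversible betaine formation should place the new C–C bond equatorial, to give the spiro-epoxide F2. The CH2 terminus of F2 is then opened with hydride (LiEt3BH, THF, 0 °C). This returns to the route at compound 10.

Step 10: the C–Br bond may be lost by hydrogenolysis, or hydrogen may be delivered to the wrong face. The fallback sets out from ketone 11 and bypasses steps 8 to 10. Compound 11 is converted into the hydrazone F3 (N2H4·H2O, EtOH, reflux) and F3 into the geminal dibromide F4 (CuBr2, LiOt-Bu, THF). One bromine of F4 is then removed with Bu3SnH (1 equiv, Et3B/air, toluene, −78 °C), the α-bromo radical taking hydrogen from the axial direction. This returns to the route at compound 14.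

Further compounds
F1 | step 5 | 3-[3-(2-bromopropan-2-yl)-2-methyl-6-oxo-2-(3-oxopropyl)cyclohexyl]propanenitrile | N#CCC[C@@H]1[C@](C)(CCC=O)[C@@H](C(C)(C)Br)CCC1=O
F2 | step 6 | C8 spiro-epoxide of 9 (oxygen axial, syn to the C10 methyl) | N#CCC[C@@H]1[C@]2(C)CCC(O)C(C)(C)[C@H]2CC[C@]13CO3
F3 | step 10 | hydrazone of ketone 11 | N#CCC[C@@H]1[C@]2(C)CCC(=NN)C(C)(C)[C@H]2CC[C@@]1(C)O
F4 | step 10 | 3,3-dibromide derived from 11 | N#CCC[C@@H]1[C@]2(C)CCC(Br)(Br)C(C)(C)[C@H]2CC[C@@]1(C)O
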